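## Retrosynthetic overview

1. Locants: C6 = spiro carbon; ring A = C6–C7(Me)=C8–C9–C10(Br)–C11(Me)2; ring B = C6–C1–C2(Br)–C3(Me)(OH)–C4–C5. Enabling feature: C6 holds both the vinylic C7 of ring A and the C1–C2 arm of ring B, so C7 and C2 can be tied together as the double bond of a 1-methylcyclobutene (C6–C7=C2–C1) that stores ring strain and one olefin carbon of each ring.
2. Target ⇒ 10-bromo-α-chamigrene by bromohydrin formation across C2=C3 (last step).
3. 10-Bromo-α-chamigrene ⇒ a monocyclic cyclobutene triene: ring-opening/double ring-closing metathesis cleaves C7=C2 and forms C7=C8 (ring A) and C2=C3 (ring B) in one operation.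
4. Cyclobutene ⇒ C10–Br by allylboration and Appel inversion; C6–C11 bond (vicinal quaternary carbons) by an Ireland–Claisen shift of a cyclobutenyl isobutyrate that relays a CBS-set carbinol configuration to C6; cyclobutenone from ketene, an ynol ether and a homomethallyl Grignard reagent.
5. Ring order: temporary cyclobutene (step 1), then rings A and B together (step 10).

Key step: step 10

Assumption: 1-ethoxyprop-1-yne and (+)-Ipc2B(allyl) (the reagent derived from (−)-α-pinene) are taken as purchasable, and the 2-cyclobutenol derivatives 9–13 are kept at or below 40 °C to avoid electrocyclic ring opening.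

## Route

Step 1
Reactants: 1 1-ethoxyprop-1-yne; 2 acetyl chloride
Product: 4 3-ethoxy-2-methylcyclobut-2-en-1-one, via ketene 3 (not isolated)
Conditions: Et3N, Et2O, 0 → 23 °C (2 added slowly)
Reagents that add atoms: none
Why: Dehydrochlorination of 2 gives ketene, which should undergo the thermal [2+2] cycloaddition with the ynol ether (Wasserman-type cyclobutenone synthesis), the nucleophilic methyl-bearing alkyne carbon bonding to the ketene carbonyl carbon so that the methyl group ends next to C=O; no stereocenter is formed.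

Step 2
Reactants: 4 3-ethoxy-2-methylcyclobut-2-en-1-one; 5 4-bromo-2-methylbut-1-ene
Product: 8 2-methyl-3-(3-methylbut-3-en-1-yl)cyclobut-2-en-1-one, via Grignard reagent 6 (not isolated), via tertiary carbinol 7 (not isolated)
Conditions: 5, Mg, THF, 23 °C; then 4, −78 → 0 °C; 1 M HCl, 0 °C
Reagents that add atoms: water, O
Why: 1,2-Addition of the Grignard reagent to the vinylogous ester followed by acid-mediated 1,3-carbonyl transposition (Stork–Danheiser type: loss of the carbinol OH, hydration of the ethoxy-stabilised cation, loss of ethanol) should place the side chain on the β-carbon of the new cyclobutenone; no stereocenter remains.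

Step 3
Reactants: 8 2-methyl-3-(3-methylbut-3-en-1-yl)cyclobut-2-en-1-one
Product: 10 (1S)-2-methyl-3-(3-methylbut-3-en-1-yl)cyclobut-2-en-1-ol, via catechol borate 9 (not isolated)
Conditions: (R)-2-methyl-CBS-oxazaborolidine (20 mol%), catecholborane, toluene, −78 °C; MeOH, then pH 10 buffer
Reagents that add atoms: none
Why: Corey–Bakshi–Shibata reduction, in which the (R)-oxazaborolidine differentiates the alkenyl flank (large) from the CH2 flank (small) and should deliver hydride to give the (S)-carbinol, catecholborane being chosen because it does not hydroborate the 1,1-disubstituted alkene at −78 °C.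

Step 4
Reactants: 10 (1S)-2-methyl-3-(3-methylbut-3-en-1-yl)cyclobut-2-en-1-ol
Product: 11 (1S)-2-methyl-3-(3-methylbut-3-en-1-yl)cyclobut-2-en-1-yl 2-methylpropanoate
Conditions: iPrCOCl, pyridine, DMAP (cat.), CH2Cl2, 0 °C
Reagents that add atoms: isobutyryl chloride, CC(C)C(Cl)=O
Why: DMAP-catalysed acylation of the secondary allylic alcohol under non-alkoxide conditions (so that no oxy-anion-accelerated cyclobutene opening can occur) should give the ester with the carbinol stereocenter untouched.

Step 5
Reactants: 11 (1S)-2-methyl-3-(3-methylbut-3-en-1-yl)cyclobut-2-en-1-yl 2-methylpropanoate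
Product: 14 2-methyl-2-[(1R)-2-methyl-1-(3-methylbut-3-en-1-yl)cyclobut-2-en-1-yl]propanoic acid, via silyl ketene acetal 12 (not isolated), via silyl ester 13 (not isolated)
Conditions: LiN(iPr)2, THF, −78 °C; Me3SiCl; −78 → 40 °C; 1 M HCl work-up
Reagents that add atoms: none
Why: Proposed new method: the isobutyrate enolate is trapped as the silyl ketene acetal, whose [3,3] shift through a boat-like, bicyclo[3.1.1]-type transition state should deliver the Me2C carbon to the substituted ring carbon on the face that the C–O bond leaves (suprafacial 1,3-chirality transfer), so the (S)-carbinol becomes the (R)-quaternary carbon (future C6) joined to the future C11 while the double bond moves to give the 1-methylcyclobutene; the closest known reaction type is the Ireland–Claisen rearrangement of cyclohex-2-enyl and cyclopent-2-enyl esters, which builds vicinal quaternary carbons in the same way.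

Step 6
Reactants: 14 2-methyl-2-[(1R)-2-methyl-1-(3-methylbut-3-en-1-yl)cyclobut-2-en-1-yl]propanoic acid
Product: 15 2-methyl-2-[(1R)-2-methyl-1-(3-methylbut-3-en-1-yl)cyclobut-2-en-1-yl]propan-1-ol
Conditions: LiAlH4, THF, 0 → 40 °C
Reagents that add atoms: none
Why: LiAlH4 reduction of the hindered carboxylic acid to the neopentyl primary alcohol should leave the isolated alkenes, the cyclobutene and the quaternary stereocenter untouched.

Step 7
Reactants: 15 2-methyl-2-[(1R)-2-methyl-1-(3-methylbut-3-en-1-yl)cyclobut-2-en-1-yl]propan-1-ol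
Product: 16 2-methyl-2-[(1R)-2-methyl-1-(3-methylbut-3-en-1-yl)cyclobut-2-en-1-yl]propanal
Conditions: Dess–Martin periodinane, NaHCO3, CH2Cl2, 0 → 23 °C
Reagents that add atoms: none
Why: Dess–Martin oxidation of the hindered primary alcohol should give the non-enolisable aldehyde under buffered conditions that spare the alkenes.

Step 8
Reactants: 16 2-methyl-2-[(1R)-2-methyl-1-(3-methylbut-3-en-1-yl)cyclobut-2-en-1-yl]propanal
Product: 18 (3R)-2-methyl-2-[(1R)-2-methyl-1-(3-methylbut-3-en-1-yl)cyclobut-2-en-1-yl]hex-5-en-3-ol, via borinate 17 (not isolated)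
Conditions: (+)-Ipc2B(allyl), Et2O, −78 → −40 °C; then NaOH, H2O2 (aq), 0 → 23 °C
Reagents that add atoms: (+)-B-allyldiisopinocampheylborane, C=CCB([C@H]1C[C@H]2C[C@@H]([C@@H]1C)C2(C)C)[C@H]1C[C@H]2C[C@@H]([C@@H]1C)C2(C)C
Why: Brown asymmetric allylboration through a chair Zimmerman–Traxler transition state, in which the (−)-α-pinene-derived reagent should add to the Re face of the α-quaternary aldehyde and set the (R)-carbinol (future C10) by reagent control, the remote quaternary stereocenter having little say.

Step 9
Reactants: 18 (3R)-2-methyl-2-[(1R)-2-methyl-1-(3-methylbut-3-en-1-yl)cyclobut-2-en-1-yl]hex-5-en-3-ol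
Product: 19 (4R)-4-[(3S)-3-bromo-2-methylhex-5-en-2-yl]-1-methyl-4-(3-methylbut-3-en-1-yl)cyclobut-1-ene
Conditions: PPh3, CBr4, toluene, 0 → 60 °C
Reagents that add atoms: tetrabromomethane, BrC(Br)(Br)Br
Why: Appel reaction, in which bromide should displace the oxyphosphonium group in an SN2 step with inversion and turn the (R)-carbinol into the (S)-bromide, the non-ionising conditions being relied on to suppress Wagner–Meerwein shift at this pinacolyl-type carbinol.

Step 10
Reactants: 19 (4R)-4-[(3S)-3-bromo-2-methylhex-5-en-2-yl]-1-methyl-4-(3-methylbut-3-en-1-yl)cyclobut-1-ene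
Product: 20 (6R,10S)-10-bromo-3,7,11,11-tetramethylspiro[5.5]undeca-2,7-diene (10-bromo-α-chamigrene)
Conditions: second-generation Hoveyda–Grubbs catalyst [RuCl2(H2IMes)(=CH-C6H4-2-OiPr)] (5 mol%), CH2Cl2 (2 mM), 40 °C, argon sparge
Reagents that add atoms: none
Why: The catalyst should load on the monosubstituted C8 vinyl group, and the C8 alkylidene then adds across the strained C7=C2 bond of the cyclobutene with C8 bonding to C7, so that cycloreversion opens the four-membered ring (about 30 kcal/mol of strain released), closes ring A at the trisubstituted C7=C8 bond and leaves a C2 alkylidene on the C1 arm, which closes ring B on the 1,1-disubstituted alkene of the C5–C4–C3 arm and gives off the methylidene (ethylene overall). The closest known reaction type is the tandem ring-opening/ring-closing (ring-rearrangement) metathesis of cyclobutenes that carry two olefinic tethers. Ring A is closed by ring-opening/ring-closing metathesis (six-membered, new C7=C8 bond) and ring B by ring-closing metathesis (six-membered, new C2=C3 bond). No stereocenter is created: C6 and C10 are carried through, the quaternary cyclobutene carbon becoming the spiro centre because no bond to it is broken. The step needs the C8 alkylidene to attack C7 and not C2, which the six- against seven-membered ring and the placing of the metal on the less substituted carbon secure, and it needs ring closure to beat oligomerisation, which high dilution and the hindered trisubstituted cyclobutene secure; direct ring closure between the two tethers would require an eight-membered ring. The secondary bromide is inert to the ruthenium alkylidene.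

Step 11
Reactants: 20 (6R,10S)-10-bromo-3,7,11,11-tetramethylspiro[5.5]undeca-2,7-diene
Product: 21 (2R,3R,6R,10S)-2,10-dibromo-3,7,11,11-tetramethylspiro[5.5]undec-7-en-3-ol
Conditions: NBS, acetone–H2O (4:1), 0 °C, dark
Reagents that add atoms: N-bromosuccinimide, O=C1CCC(=O)N1Br; water, O
Why: Bromohydrin formation, in which NBS should attack the more accessible ring B alkene (the ring A alkene is flanked by the quaternary C6 and C11), the bromonium ion forming on the face away from the axially placed C7 and its methyl group (C11 equatorial on ring B) and water opening it anti at the tertiary C3 (Markovnikov), which puts Br at C2 cis to C11 and OH at C3 cis to C7, the product relaxing to the chair with both equatorial.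

## Compound list

1 | 1-ethoxyprop-1-yne | CCOC#CC | starting material
2 | acetyl chloride | CC(Cl)=O | starting material
3 | ketene (ethenone) | C=C=O | intermediate
4 | 3-ethoxy-2-methylcyclobut-2-en-1-one | CCOC1=C(C)C(=O)C1 | intermediate
5 | 4-bromo-2-methylbut-1-ene | CC(=C)CCBr | starting material
6 | (3-methylbut-3-en-1-yl)magnesium bromide | CC(=C)CC[Mg]Br | intermediate
7 | 3-ethoxy-2-methyl-1-(3-methylbut-3-en-1-yl)cyclobut-2-en-1-ol (racemic; present as its magnesium alkoxide before the acid quench) | CCOC1=C(C)C(O)(CCC(C)=C)C1 | intermediate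
8 | 2-methyl-3-(3-methylbut-3-en-1-yl)cyclobut-2-en-1-one | CC1=C(CCC(C)=C)CC1=O | intermediate
9 | 2-{[(1S)-2-methyl-3-(3-methylbut-3-en-1-yl)cyclobut-2-en-1-yl]oxy}-1,3,2-benzodioxaborole | B1(O[C@H]2CC(CCC(C)=C)=C2C)Oc2ccccc2O1 | intermediate
10 | (1S)-2-methyl-3-(3-methylbut-3-en-1-yl)cyclobut-2-en-1-ol | O[C@H]1CC(CCC(C)=C)=C1C | intermediate
11 | (1S)-2-methyl-3-(3-methylbut-3-en-1-yl)cyclobut-2-en-1-yl 2-methylpropanoate | CC(C)C(=O)O[C@H]1CC(CCC(C)=C)=C1C | intermediate
12 | trimethylsilyl ketene acetal of 11: 2-methyl-1-{[(1S)-2-methyl-3-(3-methylbut-3-en-1-yl)cyclobut-2-en-1-yl]oxy}-1-(trimethylsilyloxy)prop-1-ene | CC(C)=C(O[Si](C)(C)C)O[C@H]1CC(CCC(C)=C)=C1C | intermediate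
13 | trimethylsilyl 2-methyl-2-[(1R)-2-methyl-1-(3-methylbut-3-en-1-yl)cyclobut-2-en-1-yl]propanoate | C[Si](C)(C)OC(=O)C(C)(C)[C@@]1(CCC(C)=C)C(C)=CC1 | intermediate
14 | 2-methyl-2-[(1R)-2-methyl-1-(3-methylbut-3-en-1-yl)cyclobut-2-en-1-yl]propanoic acid | OC(=O)C(C)(C)[C@@]1(CCC(C)=C)C(C)=CC1 | intermediate
15 | 2-methyl-2-[(1R)-2-methyl-1-(3-methylbut-3-en-1-yl)cyclobut-2-en-1-yl]propan-1-ol | OCC(C)(C)[C@@]1(CCC(C)=C)C(C)=CC1 | intermediate
16 | 2-methyl-2-[(1R)-2-methyl-1-(3-methylbut-3-en-1-yl)cyclobut-2-en-1-yl]propanal | O=CC(C)(C)[C@@]1(CCC(C)=C)C(C)=CC1 | intermediate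
17 | O-[bis(isopinocampheyl)boryl] derivative of 18 (isopinocampheyl groups from (−)-α-pinene) | C=CC[C@@H](OB([C@H]2C[C@H]3C[C@@H]([C@@H]2C)C3(C)C)[C@H]2C[C@H]3C[C@@H]([C@@H]2C)C3(C)C)C(C)(C)[C@@]1(CCC(C)=C)C(C)=CC1 | intermediate
18 | (3R)-2-methyl-2-[(1R)-2-methyl-1-(3-methylbut-3-en-1-yl)cyclobut-2-en-1-yl]hex-5-en-3-ol | C=CC[C@@H](O)C(C)(C)[C@@]1(CCC(C)=C)C(C)=CC1 | intermediate
19 | (4R)-4-[(3S)-3-bromo-2-methylhex-5-en-2-yl]-1-methyl-4-(3-methylbut-3-en-1-yl)cyclobut-1-ene | C=CC[C@H](Br)C(C)(C)[C@@]1(CCC(C)=C)C(C)=CC1 | intermediate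
20 | (6R,10S)-10-bromo-3,7,11,11-tetramethylspiro[5.5]undeca-2,7-diene (10-bromo-α-chamigrene) | CC1=CC[C@H](Br)C(C)(C)[C@@]12CCC(C)=CC2 | intermediate
21 | (2R,3R,6R,10S)-2,10-dibromo-3,7,11,11-tetramethylspiro[5.5]undec-7-en-3-ol | CC1=CC[C@H](Br)C(C)(C)[C@@]12CC[C@@](C)(O)[C@H](Br)C2 | target

## Step count and risks

Total step count: 11. Longest linear sequence: 11 steps (from 1).

The three steps most likely to fail:

1. Step 5 (proposed new method). The silyl ketene acetal may not reach the boat-like transition state on the four-membered ring, so that ionisation of the allylic ester, thermal ring opening of the cyclobutene or simple return of 11 on hydrolysis outruns the [3,3] shift. Fallback, setting out from 8 and using known chemistry only: Mukaiyama–Michael addition of 1-methoxy-2-methyl-1-(trimethylsilyloxy)prop-1-ene to 8 (cat. HNTf2, CH2Cl2, −78 °C) should join the two quaternary carbons and give the regiodefined racemic silyl enol ether methyl 2-methyl-2-[2-methyl-1-(3-methylbut-3-en-1-yl)-3-(trimethylsilyloxy)cyclobut-2-en-1-yl]propanoate F1. CsF and PhNTf2 (DME) would convert it into the enol triflate methyl 2-methyl-2-[2-methyl-1-(3-methylbut-3-en-1-yl)-3-(trifluoromethylsulfonyloxy)cyclobut-2-en-1-yl]propanoate F2. Reduction with Pd(OAc)2, PPh3, Bu3N and HCO2H (DMF, 60 °C) should give the racemic cyclobutene ester methyl 2-methyl-2-[2-methyl-1-(3-methylbut-3-en-1-yl)cyclobut-2-en-1-yl]propanoate F3. LiAlH4 then gives racemic 2-methyl-2-[2-methyl-1-(3-methylbut-3-en-1-yl)cyclobut-2-en-1-yl]propan-1-ol F4, whose enantiomers are separated by preparative chromatography on a chiral stationary phase; the (R)-enantiomer is 15, where the route is rejoined.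

2. Step 9. At the carbinol flanked by the CMe2 group, elimination toward the 1,3-diene or a methyl shift from the oxyphosphonium ion may outrun backside displacement, and partial ionisation would erode the configuration. Fallback, setting out from 18: activation and displacement are separated. NaH and N,N'-sulfonyldiimidazole (THF, −30 °C) should give the isolable (3R)-2-methyl-2-[(1R)-2-methyl-1-(3-methylbut-3-en-1-yl)cyclobut-2-en-1-yl]hex-5-en-3-yl 1H-imidazole-1-sulfonate F5, which is displaced with inversion by LiBr (DMF, 40 °C) to give 19, where the route is rejoined.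

3. Step 11. Facial selectivity of bromonium formation on ring B may be poor if the two half-chairs of ring B are close in energy, giving the C2,C3-diastereomeric bromohydrin, and some attack on the ring A alkene or transannular capture of the C3 cation may occur. Fallback, setting out from 20: the oxygen is placed first under reagent control. Epoxidation with the L-fructose-derived Shi ketone, KHSO5 and K2CO3 (MeCN–dimethoxymethane–buffer, 0 °C; face assigned by analogy with 1-phenylcyclohexene) should give (2S,3R,6R,10S)-10-bromo-2,3-epoxy-3,7,11,11-tetramethylspiro[5.5]undec-7-ene F6 with the oxygen cis to C7. Li2NiBr4 (THF, 0 °C) then delivers bromide to the secondary C2 with inversion to give 21.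

Further compounds

F1 | step 5 | methyl 2-methyl-2-[2-methyl-1-(3-methylbut-3-en-1-yl)-3-(trimethylsilyloxy)cyclobut-2-en-1-yl]propanoate (racemic) | COC(=O)C(C)(C)C1(CCC(C)=C)CC(O[Si](C)(C)C)=C1C
F2 | step 5 | methyl 2-methyl-2-[2-methyl-1-(3-methylbut-3-en-1-yl)-3-(trifluoromethylsulfonyloxy)cyclobut-2-en-1-yl]propanoate (racemic) | COC(=O)C(C)(C)C1(CCC(C)=C)CC(OS(=O)(=O)C(F)(F)F)=C1C
F3 | step 5 | methyl 2-methyl-2-[2-methyl-1-(3-methylbut-3-en-1-yl)cyclobut-2-en-1-yl]propanoate (racemic) | COC(=O)C(C)(C)C1(CCC(C)=C)C(C)=CC1
F4 | step 5 | 2-methyl-2-[2-methyl-1-(3-methylbut-3-en-1-yl)cyclobut-2-en-1-yl]propan-1-ol (racemic; 15 and its enantiomer) | OCC(C)(C)C1(CCC(C)=C)C(C)=CC1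
F5 | step 9 | (3R)-2-methyl-2-[(1R)-2-methyl-1-(3-methylbut-3-en-1-yl)cyclobut-2-en-1-yl]hex-5-en-3-yl 1H-imidazole-1-sulfonate | C=CC[C@@H](OS(=O)(=O)n1ccnc1)C(C)(C)[C@@]1(CCC(C)=C)C(C)=CC1
F6 | step 11 | (2S,3R,6R,10S)-10-bromo-2,3-epoxy-3,7,11,11-tetramethylspiro[5.5]undec-7-ene | CC1=CC[C@H](Br)C(C)(C)[C@@]12CC[C@@](C)(O3)[C@@H]3C2
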